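**Retrosynthetic overview**
1. Target ⇒ removal of two TBS ethers; the (Z)-enoate side chain ⇒ Still–Gennari olefination between a C3 phosphonoacetate of the decalin and (R)-2-(angeloyloxy)butanal.
2. Equatorial C3–OH and saturated C1–C2 ⇒ one dissolving-metal reduction of a ring-A enone; enone ⇒ 3-silyloxy-Δ1 cycloadduct; C15 methyl ⇒ formyl group (tosylhydrazone reduction).
3. Key disconnection: C3–C4 and C5–C10 by an intramolecular Diels–Alder reaction of an acyclic trienal. Enabling feature: ring A (C1–C5, C10) is a cyclohexane with oxygen on C3 and cis methyls on C4/C5, so it is the adduct of a 1-oxy-diene C3=C2–C1=C10 and an (E)-trisubstituted alkene C4=C5, while the ring-B chain C6–C7–C8–C9 (isopropenyl and both oxygens in place) is a four-atom tether from C5 to C10; the C4 methyl is carried as CHO to activate the dienophile.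
4. Trienal ⇒ C9–C10 by a non-chelation-controlled vinylogous Mukaiyama aldol reaction and soft enolisation to the diene; C7–C8 and the isopropenyl group ⇒ catalytic asymmetric glyoxylate-ene reaction of an achiral skipped dienoate (one Suzuki–Miyaura coupling).
5. Ring order: no ring exists before the key step; ring B (tether ring) and ring A (cycloadduct ring) are closed together.

Key step: step 9

Remark: eremophilane numbering is used (ring A = C1–C5, C10; ring B = C5–C10; C14 on C5, C15 on C4, isopropenyl C11–C13 on C7; β = face of the C5 methyl; target = 3R,4R,5R,7S,8R,9S,10R), and 1, 2, 4, 8, 21, 23 and 24 are taken as purchasable in the stated geometric or enantiomeric form.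

Step 1
Reactants: 1 methyl (2E)-4-bromo-3-methylbut-2-enoate; 2 4,4,5,5-tetramethyl-2-(2-methylprop-1-en-1-yl)-1,3,2-dioxaborolane
Product: 3 methyl (2E)-3,6-dimethylhepta-2,5-dienoate
Conditions: Pd(PPh3)4 (5 mol %), K3PO4, THF/H2O, 50 °C
Reagents that add atoms: none
Why: Suzuki–Miyaura allyl–alkenyl coupling through a π-allylpalladium intermediate should join the unsubstituted allyl terminus to the alkenyl group, keeping the enoate conjugated and E; no stereocenter is formed.

Step 2
Reactants: 3 methyl (2E)-3,6-dimethylhepta-2,5-dienoate (1.5 equiv); 4 ethyl glyoxylate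
Product: 5 1-ethyl 7-methyl (2R,3S,5E)-2-hydroxy-5-methyl-3-(prop-1-en-2-yl)hept-5-enedioate
Conditions: (R)-BINOL/TiCl2(OiPr)2 (10 mol %), 4 Å MS, CH2Cl2, −30 °C
Reagents that add atoms: none
Why: Catalytic enantioselective glyoxylate-ene reaction at the electron-rich trisubstituted alkene (the enoate alkene is inert) should form the C7–C8 bond at the CH terminus with hydrogen transfer from a geminal methyl, which unveils the isopropenyl group; the titanium–BINOL complex sets the carbinol C8 (R, by analogy with 1,1-disubstituted alkenes) and the cyclic ene transition state places C7 syn to it (7S).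

Step 3
Reactants: 5 1-ethyl 7-methyl (2R,3S,5E)-2-hydroxy-5-methyl-3-(prop-1-en-2-yl)hept-5-enedioate
Product: 6 1-ethyl 7-methyl (2R,3S,5E)-2-(tert-butyldimethylsilyloxy)-5-methyl-3-(prop-1-en-2-yl)hept-5-enedioate
Conditions: TBSOTf, 2,6-lutidine, CH2Cl2, −78 to 0 °C
Reagents that add atoms: tert-butyldimethylsilyl trifluoromethanesulfonate, CC(C)(C)[Si](C)(C)OS(=O)(=O)C(F)(F)F
Why: Silylation of the hindered α-hydroxy ester with the silyl triflate installs a bulky, non-chelating group needed for step 5; no stereocenter is touched.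

Step 4
Reactants: 6 1-ethyl 7-methyl (2R,3S,5E)-2-(tert-butyldimethylsilyloxy)-5-methyl-3-(prop-1-en-2-yl)hept-5-enedioate
Product: 7 methyl (2E,5S,6R)-6-(tert-butyldimethylsilyloxy)-3-methyl-7-oxo-5-(prop-1-en-2-yl)hept-2-enoate
Conditions: i-Bu2AlH (1.05 equiv), CH2Cl2, −78 °C; aqueous work-up
Reagents that add atoms: none
Why: Partial hydride reduction of an ester to the aldehyde should be selective because the α-silyloxy ethyl ester is far more electrophilic than the β,β-disubstituted enoate and its tetrahedral aluminate is stable at −78 °C; the aldehyde is used at once so that C8 does not epimerise.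

Step 5
Reactants: 7 methyl (2E,5S,6R)-6-(tert-butyldimethylsilyloxy)-3-methyl-7-oxo-5-(prop-1-en-2-yl)hept-2-enoate; 8 (E)-1-(trimethylsilyloxy)buta-1,3-diene
Product: 9 methyl (2E,5S,6R,7S,9E)-6-(tert-butyldimethylsilyloxy)-7-hydroxy-3-methyl-11-oxo-5-(prop-1-en-2-yl)undeca-2,9-dienoate
Conditions: BF3·OEt2 (1.1 equiv), CH2Cl2, −78 °C; aq. NaHCO3
Reagents that add atoms: none
Why: Vinylogous Mukaiyama aldol reaction at the γ-carbon of the silyl dienol ether should give the (E)-δ-hydroxy enal directly; with a monodentate Lewis acid and the α-OTBS group, non-chelation control (nucleophile anti to the silyloxy group) gives the 8,9-anti relationship (9S).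

Step 6
Reactants: 9 methyl (2E,5S,6R,7S,9E)-6-(tert-butyldimethylsilyloxy)-7-hydroxy-3-methyl-11-oxo-5-(prop-1-en-2-yl)undeca-2,9-dienoate
Product: 10 methyl (2E,5S,6R,7S,9E)-6,7-bis(tert-butyldimethylsilyloxy)-3-methyl-11-oxo-5-(prop-1-en-2-yl)undeca-2,9-dienoate
Conditions: TBSOTf, 2,6-lutidine, CH2Cl2, −78 °C
Reagents that add atoms: tert-butyldimethylsilyl trifluoromethanesulfonate, CC(C)(C)[Si](C)(C)OS(=O)(=O)C(F)(F)F
Why: Silylation of the secondary alcohol; the weak base 2,6-lutidine at low temperature should not enolise the enal, and no stereocenter is touched.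

Step 7
Reactants: 10 methyl (2E,5S,6R,7S,9E)-6,7-bis(tert-butyldimethylsilyloxy)-3-methyl-11-oxo-5-(prop-1-en-2-yl)undeca-2,9-dienoate
Product: 11 methyl (2E,5S,6R,7S,8E,10E)-6,7-bis(tert-butyldimethylsilyloxy)-3-methyl-5-(prop-1-en-2-yl)-11-(triethylsilyloxy)undeca-2,8,10-trienoate
Conditions: TESOTf, Et3N, Et2O, −78 to 0 °C
Reagents that add atoms: triethylsilyl trifluoromethanesulfonate, CC[Si](CC)(CC)OS(=O)(=O)C(F)(F)F
Why: Soft (vinylogous) enolisation: O-silylation of the s-trans enal and γ-deprotonation at C10 should give the (1E,3E)-1-silyloxy diene, while the ester is not enolised under these conditions; the labile TES group is chosen so that C3 can later be unmasked beside the TBS ethers.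

Step 8
Reactants: 11 methyl (2E,5S,6R,7S,8E,10E)-6,7-bis(tert-butyldimethylsilyloxy)-3-methyl-5-(prop-1-en-2-yl)-11-(triethylsilyloxy)undeca-2,8,10-trienoate
Product: 12 (2E,5S,6R,7S,8E,10E)-6,7-bis(tert-butyldimethylsilyloxy)-3-methyl-5-(prop-1-en-2-yl)-11-(triethylsilyloxy)undeca-2,8,10-trien-1-ol
Conditions: i-Bu2AlH (2.5 equiv), PhMe, −78 °C; aqueous work-up
Reagents that add atoms: none
Why: 1,2-Reduction of the enoate to the allylic alcohol by the aluminium hydride; the silyl dienol ether and the silyl ethers are stable to this reagent and to a neutral work-up.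

Step 9
Reactants: 12 (2E,5S,6R,7S,8E,10E)-6,7-bis(tert-butyldimethylsilyloxy)-3-methyl-5-(prop-1-en-2-yl)-11-(triethylsilyloxy)undeca-2,8,10-trien-1-ol
Product: 14 8α,9α-bis(tert-butyldimethylsilyloxy)-3β-(triethylsilyloxy)-10αH-eremophila-1,11-dien-15-al (4β-formyl; 5β-methyl; 7α-isopropenyl; trans-fused), via trienal 13 (not isolated)
Conditions: MnO2, CH2Cl2, rt; filter; then Me2AlCl (1.1 equiv), CH2Cl2, −78 to −30 °C; aq. NaHCO3
Reagents that add atoms: none
Why: MnO2 oxidises the allylic alcohol to the (E)-enal, whose complexation by Me2AlCl triggers a normal-demand, asynchronous concerted intramolecular Diels–Alder reaction with the 1-silyloxy diene (type 1; closest known type: Lewis-acid-promoted cyclisation of deca-2,8,10-trienals to trans-decalins), the nucleophilic diene terminus C10 bonding to the β-carbon C5 and C3 to C4. Ring A is closed by the [4+2] event itself and ring B as the six-membered tether ring, through a chair with the tether exo. The cis C4/C5 pair (formyl and C14 methyl) follows from the E geometry of the enal, the C3/C10 relationship from the E,E diene, and the trans ring fusion together with the 3β,4β arrangement from the endo position of the aluminium-bound formyl group, which sits trans to the tether on the alkene. The absolute sense at C5 and C10 is set by the tether stereocenters, because only one chair has the C7 isopropenyl and C9 silyloxy groups equatorial (C8 silyloxy axial), whereas the other diene face would place both syn-axial to the new C5 methyl. The step needs endo-over-exo and diene-face selectivity, which the Lewis acid on the E enal and the C7/C9 substituents should secure, while regiochemistry is fixed by the four-carbon tether and is electronically matched (donor on C3, acceptor on C4). The C3 configuration formed here is provisional and is reset in steps 12 and 13.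

Step 10
Reactants: 14 8α,9α-bis(tert-butyldimethylsilyloxy)-3β-(triethylsilyloxy)-10αH-eremophila-1,11-dien-15-al
Product: 16 8α,9α-bis(tert-butyldimethylsilyloxy)-3β-(triethylsilyloxy)-10αH-eremophila-1,11-diene, via tosylhydrazone 15 (not isolated)
Conditions: TsNHNH2, THF, rt; catecholborane, CHCl3, 0 °C; NaOAc·3H2O, 60 °C
Reagents that add atoms: none
Why: Mild Wolff–Kishner-type deoxygenation (hydride addition to the tosylhydrazone, then acetate-triggered loss of sulfinate and N2) should turn the activating formyl group into the C15 methyl without touching the alkenes or silyl ethers; C4 keeps its equatorial 4β configuration.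

Step 11
Reactants: 16 8α,9α-bis(tert-butyldimethylsilyloxy)-3β-(triethylsilyloxy)-10αH-eremophila-1,11-diene
Product: 17 8α,9α-bis(tert-butyldimethylsilyloxy)-10αH-eremophila-1,11-dien-3β-ol
Conditions: PPTS (cat.), MeOH/CH2Cl2, rt
Reagents that add atoms: none
Why: Acid-catalysed methanolysis should cleave the triethylsilyl ether selectively, because the secondary TBS ethers react much more slowly.

Step 12
Reactants: 17 8α,9α-bis(tert-butyldimethylsilyloxy)-10αH-eremophila-1,11-dien-3β-ol
Product: 18 8α,9α-bis(tert-butyldimethylsilyloxy)-10αH-eremophila-1,11-dien-3-one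
Conditions: Dess–Martin periodinane, NaHCO3, CH2Cl2, rt
Reagents that add atoms: none
Why: Dess–Martin oxidation of the hindered allylic alcohol to the conjugated enone under buffered conditions; this erases the provisional C3 center and makes the C1–C2 alkene the only conjugated one.

Step 13
Reactants: 18 8α,9α-bis(tert-butyldimethylsilyloxy)-10αH-eremophila-1,11-dien-3-one
Product: 20 8α,9α-bis(tert-butyldimethylsilyloxy)-10αH-eremophil-11-en-3α-ol, via saturated ketone 19 (not isolated)
Conditions: Li, NH3(l)/THF, −78 °C; then MeOH, −33 °C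
Reagents that add atoms: none
Why: Dissolving-metal (Birch-type) reduction should first reduce the enone to its enolate and, once methanol is added, reduce the ketone under thermodynamic control to the equatorial 3α alcohol (hydride reagents would be steered to the wrong face by the syn-axial C5 methyl); the isolated isopropenyl alkene and the silyl ethers are inert and the C4 methyl stays equatorial.

Step 14
Reactants: 20 8α,9α-bis(tert-butyldimethylsilyloxy)-10αH-eremophil-11-en-3α-ol; 21 2-[bis(2,2,2-trifluoroethoxy)phosphoryl]acetic acid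
Product: 22 8α,9α-bis(tert-butyldimethylsilyloxy)-10αH-eremophil-11-en-3α-yl 2-[bis(2,2,2-trifluoroethoxy)phosphoryl]acetate
Conditions: EDC·HCl, DMAP (cat.), CH2Cl2, rt
Reagents that add atoms: none
Why: Steglich-type carbodiimide esterification of the equatorial C3 alcohol with retention at C3.

Step 15
Reactants: 23 angelic acid ((2Z)-2-methylbut-2-enoic acid); 24 methyl (2R)-2-hydroxybutanoate
Product: 26 methyl (2R)-2-{[(2Z)-2-methylbut-2-enoyl]oxy}butanoate, via mixed anhydride 25 (not isolated)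
Conditions: 2,4,6-trichlorobenzoyl chloride, Et3N, PhMe, rt; then 24, 80 °C
Reagents that add atoms: none
Why: Yamaguchi-type mixed-anhydride esterification without a nucleophilic catalyst should avoid the conjugate-addition pathway that isomerises angelates to tiglates; the stereocenter of 24 is not involved.

Step 16
Reactants: 26 methyl (2R)-2-{[(2Z)-2-methylbut-2-enoyl]oxy}butanoate
Product: 27 (2R)-1-oxobutan-2-yl (2Z)-2-methylbut-2-enoate
Conditions: i-Bu2AlH (1.0 equiv), CH2Cl2, −78 °C; aqueous work-up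
Reagents that add atoms: none
Why: Partial hydride reduction of the activated α-acyloxy methyl ester, which is much more electrophilic than the hindered conjugated angelate; the aldehyde is used at once to avoid epimerisation.

Step 17
Reactants: 22 8α,9α-bis(tert-butyldimethylsilyloxy)-10αH-eremophil-11-en-3α-yl 2-[bis(2,2,2-trifluoroethoxy)phosphoryl]acetate; 27 (2R)-1-oxobutan-2-yl (2Z)-2-methylbut-2-enoate
Product: 28 8α,9α-bis(tert-butyldimethylsilyloxy)-10αH-eremophil-11-en-3α-yl (2Z,4R)-4-{[(2Z)-2-methylbut-2-enoyl]oxy}hex-2-enoate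
Conditions: KN(SiMe3)2, 18-crown-6, THF, −78 °C
Reagents that add atoms: none
Why: Still–Gennari olefination: the trifluoroethyl phosphonate with a dissociated potassium counter-ion should eliminate under kinetic control to the Z enoate, and the low temperature preserves the α-acyloxy stereocenter (4R).

Step 18
Reactants: 28 8α,9α-bis(tert-butyldimethylsilyloxy)-10αH-eremophil-11-en-3α-yl (2Z,4R)-4-{[(2Z)-2-methylbut-2-enoyl]oxy}hex-2-enoate
Product: 29 8α,9α-dihydroxy-10αH-eremophil-11-en-3α-yl (2Z,4R)-4-{[(2Z)-2-methylbut-2-enoyl]oxy}hex-2-enoate (CNP0382739.1)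
Conditions: HF·pyridine, pyridine, THF, 0 °C to rt
Reagents that add atoms: none
Why: Buffered fluoride cleavage of both TBS ethers under non-basic conditions that should leave the two esters, the Z enoate and the angelate unchanged.

**Compound list**
1 | methyl (2E)-4-bromo-3-methylbut-2-enoate | COC(=O)/C=C(\C)CBr | starting material
2 | 4,4,5,5-tetramethyl-2-(2-methylprop-1-en-1-yl)-1,3,2-dioxaborolane | CC(C)=CB1OC(C)(C)C(C)(C)O1 | starting material
3 | methyl (2E)-3,6-dimethylhepta-2,5-dienoate | COC(=O)/C=C(\C)CC=C(C)C | intermediate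
4 | ethyl glyoxylate | CCOC(=O)C=O | starting material
5 | 1-ethyl 7-methyl (2R,3S,5E)-2-hydroxy-5-methyl-3-(prop-1-en-2-yl)hept-5-enedioate | C=C(C)[C@@H]([C@@H](O)C(=O)OCC)C/C(C)=C/C(=O)OC | intermediate
6 | 1-ethyl 7-methyl (2R,3S,5E)-2-(tert-butyldimethylsilyloxy)-5-methyl-3-(prop-1-en-2-yl)hept-5-enedioate | C=C(C)[C@@H]([C@@H](O[Si](C)(C)C(C)(C)C)C(=O)OCC)C/C(C)=C/C(=O)OC | intermediate
7 | methyl (2E,5S,6R)-6-(tert-butyldimethylsilyloxy)-3-methyl-7-oxo-5-(prop-1-en-2-yl)hept-2-enoate | C=C(C)[C@@H]([C@@H](O[Si](C)(C)C(C)(C)C)C=O)C/C(C)=C/C(=O)OC | intermediate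
8 | (E)-1-(trimethylsilyloxy)buta-1,3-diene | C=C/C=C/O[Si](C)(C)C | starting material
9 | methyl (2E,5S,6R,7S,9E)-6-(tert-butyldimethylsilyloxy)-7-hydroxy-3-methyl-11-oxo-5-(prop-1-en-2-yl)undeca-2,9-dienoate | C=C(C)[C@@H]([C@@H](O[Si](C)(C)C(C)(C)C)[C@@H](O)C/C=C/C=O)C/C(C)=C/C(=O)OC | intermediate
10 | methyl (2E,5S,6R,7S,9E)-6,7-bis(tert-butyldimethylsilyloxy)-3-methyl-11-oxo-5-(prop-1-en-2-yl)undeca-2,9-dienoate | C=C(C)[C@@H]([C@@H](O[Si](C)(C)C(C)(C)C)[C@@H](O[Si](C)(C)C(C)(C)C)C/C=C/C=O)C/C(C)=C/C(=O)OC | intermediate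
11 | methyl (2E,5S,6R,7S,8E,10E)-6,7-bis(tert-butyldimethylsilyloxy)-3-methyl-5-(prop-1-en-2-yl)-11-(triethylsilyloxy)undeca-2,8,10-trienoate | C=C(C)[C@@H]([C@@H](O[Si](C)(C)C(C)(C)C)[C@@H](O[Si](C)(C)C(C)(C)C)/C=C/C=C/O[Si](CC)(CC)CC)C/C(C)=C/C(=O)OC | intermediate
12 | (2E,5S,6R,7S,8E,10E)-6,7-bis(tert-butyldimethylsilyloxy)-3-methyl-5-(prop-1-en-2-yl)-11-(triethylsilyloxy)undeca-2,8,10-trien-1-ol | C=C(C)[C@@H]([C@@H](O[Si](C)(C)C(C)(C)C)[C@@H](O[Si](C)(C)C(C)(C)C)/C=C/C=C/O[Si](CC)(CC)CC)C/C(C)=C/CO | intermediate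
13 | (2E,5S,6R,7S,8E,10E)-6,7-bis(tert-butyldimethylsilyloxy)-3-methyl-5-(prop-1-en-2-yl)-11-(triethylsilyloxy)undeca-2,8,10-trienal | C=C(C)[C@@H]([C@@H](O[Si](C)(C)C(C)(C)C)[C@@H](O[Si](C)(C)C(C)(C)C)/C=C/C=C/O[Si](CC)(CC)CC)C/C(C)=C/C=O | intermediate
14 | 8α,9α-bis(tert-butyldimethylsilyloxy)-3β-(triethylsilyloxy)-10αH-eremophila-1,11-dien-15-al | C=C(C)[C@@H]1C[C@]2(C)[C@@H](C=O)[C@@H](O[Si](CC)(CC)CC)C=C[C@H]2[C@H](O[Si](C)(C)C(C)(C)C)[C@@H]1O[Si](C)(C)C(C)(C)C | intermediate
15 | (E)-4-methylbenzenesulfonylhydrazone of 14 | C=C(C)[C@@H]1C[C@]2(C)[C@@H](/C=N/NS(=O)(=O)c3ccc(C)cc3)[C@@H](O[Si](CC)(CC)CC)C=C[C@H]2[C@H](O[Si](C)(C)C(C)(C)C)[C@@H]1O[Si](C)(C)C(C)(C)C | intermediate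
16 | 8α,9α-bis(tert-butyldimethylsilyloxy)-3β-(triethylsilyloxy)-10αH-eremophila-1,11-diene | C=C(C)[C@@H]1C[C@]2(C)[C@@H](C)[C@@H](O[Si](CC)(CC)CC)C=C[C@H]2[C@H](O[Si](C)(C)C(C)(C)C)[C@@H]1O[Si](C)(C)C(C)(C)C | intermediate
17 | 8α,9α-bis(tert-butyldimethylsilyloxy)-10αH-eremophila-1,11-dien-3β-ol | C=C(C)[C@@H]1C[C@]2(C)[C@@H](C)[C@@H](O)C=C[C@H]2[C@H](O[Si](C)(C)C(C)(C)C)[C@@H]1O[Si](C)(C)C(C)(C)C | intermediate
18 | 8α,9α-bis(tert-butyldimethylsilyloxy)-10αH-eremophila-1,11-dien-3-one | C=C(C)[C@@H]1C[C@]2(C)[C@@H](C)C(=O)C=C[C@H]2[C@H](O[Si](C)(C)C(C)(C)C)[C@@H]1O[Si](C)(C)C(C)(C)C | intermediate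
19 | 8α,9α-bis(tert-butyldimethylsilyloxy)-10αH-eremophil-11-en-3-one | C=C(C)[C@@H]1C[C@]2(C)[C@@H](C)C(=O)CC[C@H]2[C@H](O[Si](C)(C)C(C)(C)C)[C@@H]1O[Si](C)(C)C(C)(C)C | intermediate
20 | 8α,9α-bis(tert-butyldimethylsilyloxy)-10αH-eremophil-11-en-3α-ol | C=C(C)[C@@H]1C[C@]2(C)[C@@H](C)[C@H](O)CC[C@H]2[C@H](O[Si](C)(C)C(C)(C)C)[C@@H]1O[Si](C)(C)C(C)(C)C | intermediate
21 | 2-[bis(2,2,2-trifluoroethoxy)phosphoryl]acetic acid | OC(=O)CP(=O)(OCC(F)(F)F)OCC(F)(F)F | starting material
22 | 8α,9α-bis(tert-butyldimethylsilyloxy)-10αH-eremophil-11-en-3α-yl 2-[bis(2,2,2-trifluoroethoxy)phosphoryl]acetate | C=C(C)[C@@H]1C[C@]2(C)[C@@H](C)[C@H](OC(=O)CP(=O)(OCC(F)(F)F)OCC(F)(F)F)CC[C@H]2[C@H](O[Si](C)(C)C(C)(C)C)[C@@H]1O[Si](C)(C)C(C)(C)C | intermediate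
23 | angelic acid, (2Z)-2-methylbut-2-enoic acid | C/C=C(/C)C(=O)O | starting material
24 | methyl (2R)-2-hydroxybutanoate | CC[C@@H](O)C(=O)OC | starting material
25 | (2Z)-2-methylbut-2-enoic 2,4,6-trichlorobenzoic anhydride | C/C=C(/C)C(=O)OC(=O)c1c(Cl)cc(Cl)cc1Cl | intermediate
26 | methyl (2R)-2-{[(2Z)-2-methylbut-2-enoyl]oxy}butanoate | CC[C@@H](OC(=O)/C(C)=C\C)C(=O)OC | intermediate
27 | (2R)-1-oxobutan-2-yl (2Z)-2-methylbut-2-enoate | CC[C@@H](OC(=O)/C(C)=C\C)C=O | intermediate
28 | 8α,9α-bis(tert-butyldimethylsilyloxy)-10αH-eremophil-11-en-3α-yl (2Z,4R)-4-{[(2Z)-2-methylbut-2-enoyl]oxy}hex-2-enoate | C=C(C)[C@@H]1C[C@]2(C)[C@@H](C)[C@H](OC(=O)/C=C\[C@@H](CC)OC(=O)/C(C)=C\C)CC[C@H]2[C@H](O[Si](C)(C)C(C)(C)C)[C@@H]1O[Si](C)(C)C(C)(C)C | intermediate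
29 | 8α,9α-dihydroxy-10αH-eremophil-11-en-3α-yl (2Z,4R)-4-{[(2Z)-2-methylbut-2-enoyl]oxy}hex-2-enoate (CNP0382739.1) | C=C(C)[C@@H]1C[C@]2(C)[C@@H](C)[C@H](OC(=O)/C=C\[C@@H](CC)OC(=O)/C(C)=C\C)CC[C@H]2[C@H](O)[C@@H]1O | target

**Step count and risks**
Total steps: 18. Longest linear sequence: 16 (steps 1–14, 17, 18); steps 15–16 make the side-chain aldehyde.

Step 9 (key step). What may go wrong: the aluminium Lewis acid erodes the silyl dienol ether (protodesilylation, or ionisation next to the C9 silyloxy group) before cycloaddition, or the trienal oligomerises; leakage through the exo (cis-fused) transition state is the second concern. Fallback: cycloaddition at the ester oxidation level, with no oxidant and no Lewis acid. It sets out from 11. Heating 11 in toluene (BHT, 160 °C, sealed tube) should give the decalin methyl ester F1 through the same chair arrangement of the tether, with exo isomers removed by chromatography. LiAlH4 (Et2O, 0 °C) reduces the ester to the primary alcohol F2, TsCl/pyridine gives the tosylate F3, and LiEt3BH (THF, 0 °C to rt) displaces the tosylate by hydride, which returns to the route at 16.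

Step 2. What may go wrong: the ene reaction passes through the alternative (exo) transition state, so that the catalyst still controls the carbinol center but C7 is formed anti to it. Fallback: make the anti adduct on purpose with the enantiomeric catalyst and invert the carbinol. It sets out from 3 and 4. (S)-BINOL/TiCl2(OiPr)2 under the conditions of step 2 gives the (2S,3S)-anti hydroxy diester F4. A Mitsunobu reaction (4-nitrobenzoic acid, PPh3, DIAD, THF, 0 °C) inverts C2 and gives the (2R,3S) 4-nitrobenzoate F5. K2CO3 in EtOH at 0 °C removes the nitrobenzoate and returns to the route at 5.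

Step 5. What may go wrong: the vinylogous nucleophile attacks through its α-carbon or reacts sluggishly with the hindered α-silyloxy aldehyde, and facial control is incomplete. Fallback: build the enal stepwise by an acetate Mukaiyama aldol reaction and a Wittig reaction. It sets out from 7. 1-(tert-Butylthio)-1-(trimethylsilyloxy)ethene with BF3·OEt2 (CH2Cl2, −78 °C), a two-carbon nucleophile with reliable non-chelation (1,2-anti) selectivity, gives the β-hydroxy thioester F6. TBSOTf/2,6-lutidine gives the bis-silyl ether F7, and i-Bu2AlH (CH2Cl2, −78 °C) reduces the thioester to the aldehyde F8. (Triphenylphosphoranylidene)acetaldehyde (PhMe, 60 °C) then gives the E enal and returns to the route at 10.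

**Further compounds**
F1 | step 9 | methyl 8α,9α-bis(tert-butyldimethylsilyloxy)-3β-(triethylsilyloxy)-10αH-eremophila-1,11-dien-15-oate | C=C(C)[C@@H]1C[C@]2(C)[C@@H](C(=O)OC)[C@@H](O[Si](CC)(CC)CC)C=C[C@H]2[C@H](O[Si](C)(C)C(C)(C)C)[C@@H]1O[Si](C)(C)C(C)(C)C
F2 | step 9 | 8α,9α-bis(tert-butyldimethylsilyloxy)-3β-(triethylsilyloxy)-10αH-eremophila-1,11-dien-15-ol | C=C(C)[C@@H]1C[C@]2(C)[C@@H](CO)[C@@H](O[Si](CC)(CC)CC)C=C[C@H]2[C@H](O[Si](C)(C)C(C)(C)C)[C@@H]1O[Si](C)(C)C(C)(C)C
F3 | step 9 | 8α,9α-bis(tert-butyldimethylsilyloxy)-3β-(triethylsilyloxy)-10αH-eremophila-1,11-dien-15-yl 4-methylbenzenesulfonate | C=C(C)[C@@H]1C[C@]2(C)[C@@H](COS(=O)(=O)c3ccc(C)cc3)[C@@H](O[Si](CC)(CC)CC)C=C[C@H]2[C@H](O[Si](C)(C)C(C)(C)C)[C@@H]1O[Si](C)(C)C(C)(C)C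
F4 | step 2 | 1-ethyl 7-methyl (2S,3S,5E)-2-hydroxy-5-methyl-3-(prop-1-en-2-yl)hept-5-enedioate | C=C(C)[C@@H]([C@H](O)C(=O)OCC)C/C(C)=C/C(=O)OC
F5 | step 2 | 1-ethyl 7-methyl (2R,3S,5E)-5-methyl-2-(4-nitrobenzoyloxy)-3-(prop-1-en-2-yl)hept-5-enedioate | C=C(C)[C@@H]([C@@H](OC(=O)c1ccc(cc1)[N+](=O)[O-])C(=O)OCC)C/C(C)=C/C(=O)OC
F6 | step 5 | methyl (2E,5S,6R,7S)-6-(tert-butyldimethylsilyloxy)-9-(tert-butylsulfanyl)-7-hydroxy-3-methyl-9-oxo-5-(prop-1-en-2-yl)non-2-enoate | C=C(C)[C@@H]([C@@H](O[Si](C)(C)C(C)(C)C)[C@@H](O)CC(=O)SC(C)(C)C)C/C(C)=C/C(=O)OC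
F7 | step 5 | methyl (2E,5S,6R,7S)-6,7-bis(tert-butyldimethylsilyloxy)-9-(tert-butylsulfanyl)-3-methyl-9-oxo-5-(prop-1-en-2-yl)non-2-enoate | C=C(C)[C@@H]([C@@H](O[Si](C)(C)C(C)(C)C)[C@@H](O[Si](C)(C)C(C)(C)C)CC(=O)SC(C)(C)C)C/C(C)=C/C(=O)OC
F8 | step 5 | methyl (2E,5S,6R,7S)-6,7-bis(tert-butyldimethylsilyloxy)-3-methyl-9-oxo-5-(prop-1-en-2-yl)non-2-enoate | C=C(C)[C@@H]([C@@H](O[Si](C)(C)C(C)(C)C)[C@@H](O[Si](C)(C)C(C)(C)C)CC=O)C/C(C)=C/C(=O)OC
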